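Ring C is opened at C3–C4 and at O1–C2. This leaves a salicylaldehyde, ring A with C4 as its formyl carbon and O1 as its only free hydroxyl, and an arylpropiolate that carries C3, C2 and ring B. In one pot, rhodium-catalysed hydroacylation adds the aldehyde C–H bond across the alkyne to make C3–C4, and a cinchona thiourea then closes O1 onto C2 and sets the 2S centre. The step exploits the ortho relation of O1 and the C4 carbonyl on ring A. A cumyl (2-phenylpropan-2-yl) ester on C3 directs and activates, then leaves as CO2. The 6-geranyl pattern is fixed earlier through a mirror-symmetric 4-geranyl-3,5-bis(methoxymethoxy)phenol.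

Key step: step 8

Assumption: the quinidine-derived thiourea is taken as the pseudoenantiomer that delivers O1 to the face of C2 giving 2S; if the sense proves opposite, the quinine-derived catalyst replaces it.

Abbreviations: MOM = methoxymethyl; geranyl = (2E)-3,7-dimethylocta-2,6-dien-1-yl; cumyl = 2-phenylpropan-2-yl.

Step 1
Reactants: 1 resorcinol
Product: 2 1,3-bis(methoxymethoxy)benzene
Conditions: NaH (2.4 equiv), MOMCl (2.4 equiv), DMF, 0 °C to rt
Reagents that add atoms: chloromethyl methyl ether (MOMCl), COCCl
Why: Williamson etherification of both phenoxides should give the bis-acetal, whose oxygens later direct the lithiation and leave under mild acid.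

Step 2
Reactants: 2 1,3-bis(methoxymethoxy)benzene; 3 geranyl bromide
Product: 5 2-geranyl-1,3-bis(methoxymethoxy)benzene, via aryllithium 4 (not isolated)
Conditions: n-BuLi (1.1 equiv), THF, 0 °C to rt; CuI (10 mol%), then 3, −40 °C to rt
Reagents that add atoms: none
Why: Directed ortho-metalation should occur at C2, the position flanked by both MOM ethers, and copper-assisted SN2 allylation of the aryllithium at the primary carbon of 3 should keep the E alkene.

Step 3
Reactants: 5 2-geranyl-1,3-bis(methoxymethoxy)benzene
Product: 7 4-geranyl-3,5-bis(methoxymethoxy)phenol, via arylboronate 6 (not isolated)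
Conditions: B2pin2 (0.6 equiv), [Ir(OMe)(cod)]2 (1.5 mol%), 4,4'-di-tert-butyl-2,2'-bipyridine (3 mol%), THF, 80 °C; then aq. H2O2, aq. NaOH, THF, 0 °C
Reagents that add atoms: hydrogen peroxide, OO
Why: Iridium-catalysed C–H borylation is governed by sterics and should pick C5, the only ring C–H with no ortho substituent, and oxidation of the C–B bond then gives a phenol whose two ortho positions are equivalent by the mirror plane through C1 and C4.

Step 4
Reactants: 7 4-geranyl-3,5-bis(methoxymethoxy)phenol
Product: 8 3-geranyl-6-hydroxy-2,4-bis(methoxymethoxy)benzaldehyde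
Conditions: MgCl2 (2 equiv), Et3N (4 equiv), paraformaldehyde (6 equiv), MeCN, 80 °C; aq. NH4Cl work-up
Reagents that add atoms: formaldehyde (from paraformaldehyde), C=O
Why: Magnesium-phenoxide-directed ortho-formylation (Casnati–Skattebøl reaction, hydroxymethylation followed by hydride transfer to a second formaldehyde) should act only ortho to the free hydroxyl, and since both ortho sites of 7 are the same, the formyl carbon (C4 of the target) lands between the free OH (O1) and a MOM ether, with the geranyl group between the two MOM ethers.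

Step 5
Reactants: 9 4-(methoxymethoxy)benzaldehyde
Product: 10 1-ethynyl-4-(methoxymethoxy)benzene
Conditions: dimethyl (1-diazo-2-oxopropyl)phosphonate (1.2 equiv), K2CO3 (2 equiv), MeOH, rt
Reagents that add atoms: dimethyl (1-diazo-2-oxopropyl)phosphonate, COP(=O)(OC)C(=[N+]=[N-])C(C)=O
Why: Seyferth–Gilbert homologation with the Ohira–Bestmann reagent should convert the aldehyde into the terminal alkyne under mild base that leaves the MOM ether intact.

Step 6
Reactants: 10 1-ethynyl-4-(methoxymethoxy)benzene
Product: 12 3-[4-(methoxymethoxy)phenyl]prop-2-ynoic acid, via lithium acetylide 11 (not isolated)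
Conditions: n-BuLi (1.05 equiv), THF, −78 °C; CO2 (gas), −78 to 0 °C; cold dilute HCl to pH 3
Reagents that add atoms: carbon dioxide, O=C=O
Why: Deprotonation of the terminal alkyne and carboxylation of the lithium acetylide with CO2 should give the arylpropiolic acid.

Step 7
Reactants: 12 3-[4-(methoxymethoxy)phenyl]prop-2-ynoic acid
Product: 13 cumyl 3-[4-(methoxymethoxy)phenyl]prop-2-ynoate
Conditions: 2-phenylpropan-2-yl 2,2,2-trichloroacetimidate (1.5 equiv), CH2Cl2, rt
Reagents that add atoms: 2-phenylpropan-2-yl 2,2,2-trichloroacetimidate, CC(C)(OC(=N)C(Cl)(Cl)Cl)c1ccccc1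
Why: O-Alkylation of the carboxylic acid by the trichloroacetimidate (acid-promoted transfer of the cumyl cation, driven by amide formation) should give a bulky ester without added catalyst, chosen because it ionises under far milder acid than a tert-butyl ester.

Step 8
Reactants: 8 3-geranyl-6-hydroxy-2,4-bis(methoxymethoxy)benzaldehyde; 13 cumyl 3-[4-(methoxymethoxy)phenyl]prop-2-ynoate
Product: 15 cumyl (2S,3R)-6-geranyl-5,7-bis(methoxymethoxy)-2-[4-(methoxymethoxy)phenyl]-4-oxochromane-3-carboxylate, via alkylidene β-keto ester 14 (not isolated)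
Conditions: 8 (1.0 equiv), 13 (1.2 equiv), [Rh(OMe)(cod)]2 (2.5 mol%), 1,1'-bis(diphenylphosphino)ferrocene (5 mol%), toluene, 60 °C; then −25 °C, 9-amino-9-deoxy-epi-quinidine N'-[3,5-bis(trifluoromethyl)phenyl]thiourea (10 mol%)
Reagents that add atoms: none
Why: Proposed new method: the phenoxide of 8 binds monovalent rhodium, which inserts into the aldehyde C–H bond to give a chelated acyl hydride of trivalent rhodium; the hydride adds to the aryl-bearing β-carbon of ynoate 13 and C–C reductive elimination joins C4 to C3, giving enone 14. The closest known reaction type is the rhodium-catalysed hydroacylation of alkynes by salicylaldehydes run in tandem with oxa-Michael closure to chroman-4-ones, extended here to a conjugated ynoate and handed over to a chiral organocatalyst. At −25 °C the thiourea binds the β-keto ester of 14 while its quinuclidine nitrogen delivers the phenol O1 to C2, a 6-endo-trig oxa-Michael closure of ring C of the kind known for alkylidene β-keto esters. C2 is set by the catalyst, which shields one face of the enone (the pseudoenantiomeric catalyst gives the antipode), whereas C3 settles trans by epimerisation and is removed in step 9. The step needs the acyl group on the ester-bearing alkyne carbon, which conjugate hydride delivery and the aryl group both favour, and closure through O1 alone, which is secured because O1 is the only free hydroxyl of 8. The isolated trisubstituted alkenes of the geranyl chain should not insert, and an internal ynoate avoids the oligomerisation to which terminal alkynes are prone on rhodium.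

Step 9
Reactants: 15 cumyl (2S,3R)-6-geranyl-5,7-bis(methoxymethoxy)-2-[4-(methoxymethoxy)phenyl]-4-oxochromane-3-carboxylate
Product: 18 Bonannione A [(2S)-6-geranyl-5,7-dihydroxy-2-(4-hydroxyphenyl)chroman-4-one], via β-keto acid 16 (not isolated), via tris-MOM flavanone 17 (not isolated)
Conditions: HCl (1.25 M in i-PrOH, 10 equiv), THF, 35 °C
Reagents that add atoms: none
Why: Acid-mediated solvolysis should ionise the cumyl ester (alkyl–oxygen cleavage), the β-keto acid 16 should lose CO2 through its enol without touching C2, and acetal exchange with i-PrOH should remove the three MOM groups, the secondary alcohol being too slow to esterify 16 and the acidic medium avoiding the base-induced retro-oxa-Michael opening that would racemise C2.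

Compound list
1 | resorcinol (benzene-1,3-diol) | Oc1cccc(O)c1 | starting material
2 | 1,3-bis(methoxymethoxy)benzene | COCOc1cccc(OCOC)c1 | intermediate
3 | geranyl bromide, (2E)-1-bromo-3,7-dimethylocta-2,6-diene | CC(C)=CCC/C(C)=C/CBr | starting material
4 | [2,6-bis(methoxymethoxy)phenyl]lithium, formed in the flask in step 2 | [Li]c1c(OCOC)cccc1OCOC | intermediate
5 | 2-[(2E)-3,7-dimethylocta-2,6-dien-1-yl]-1,3-bis(methoxymethoxy)benzene | COCOc1cccc(OCOC)c1C/C=C(\C)CCC=C(C)C | intermediate
6 | 2-[4-geranyl-3,5-bis(methoxymethoxy)phenyl]-4,4,5,5-tetramethyl-1,3,2-dioxaborolane, formed in the flask in step 3 | COCOc1cc(B2OC(C)(C)C(C)(C)O2)cc(OCOC)c1C/C=C(\C)CCC=C(C)C | intermediate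
7 | 4-[(2E)-3,7-dimethylocta-2,6-dien-1-yl]-3,5-bis(methoxymethoxy)phenol | COCOc1cc(O)cc(OCOC)c1C/C=C(\C)CCC=C(C)C | intermediate
8 | 3-[(2E)-3,7-dimethylocta-2,6-dien-1-yl]-6-hydroxy-2,4-bis(methoxymethoxy)benzaldehyde | COCOc1cc(O)c(C=O)c(OCOC)c1C/C=C(\C)CCC=C(C)C | intermediate
9 | 4-(methoxymethoxy)benzaldehyde | COCOc1ccc(C=O)cc1 | starting material
10 | 1-ethynyl-4-(methoxymethoxy)benzene | COCOc1ccc(C#C)cc1 | intermediate
11 | lithium [4-(methoxymethoxy)phenyl]acetylide, formed in the flask in step 6 | [Li]C#Cc1ccc(OCOC)cc1 | intermediate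
12 | 3-[4-(methoxymethoxy)phenyl]prop-2-ynoic acid | COCOc1ccc(C#CC(=O)O)cc1 | intermediate
13 | 2-phenylpropan-2-yl 3-[4-(methoxymethoxy)phenyl]prop-2-ynoate | COCOc1ccc(C#CC(=O)OC(C)(C)c2ccccc2)cc1 | intermediate
14 | 2-phenylpropan-2-yl (2Z)-2-[3-geranyl-6-hydroxy-2,4-bis(methoxymethoxy)benzoyl]-3-[4-(methoxymethoxy)phenyl]prop-2-enoate, formed in the flask in step 8 | COCOc1ccc(/C=C(\C(=O)OC(C)(C)c2ccccc2)C(=O)c2c(O)cc(OCOC)c(C/C=C(\C)CCC=C(C)C)c2OCOC)cc1 | intermediate
15 | 2-phenylpropan-2-yl (2S,3R)-6-geranyl-5,7-bis(methoxymethoxy)-2-[4-(methoxymethoxy)phenyl]-4-oxochromane-3-carboxylate (2,3-trans; C3 epimerisable) | O=C1[C@H](C(=O)OC(C)(C)c2ccccc2)[C@@H](c2ccc(OCOC)cc2)Oc2cc(OCOC)c(C/C=C(\C)CCC=C(C)C)c(OCOC)c12 | intermediate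
16 | (2S,3R)-6-geranyl-5,7-bis(methoxymethoxy)-2-[4-(methoxymethoxy)phenyl]-4-oxochromane-3-carboxylic acid, formed in the flask in step 9 | O=C1[C@H](C(=O)O)[C@@H](c2ccc(OCOC)cc2)Oc2cc(OCOC)c(C/C=C(\C)CCC=C(C)C)c(OCOC)c12 | intermediate
17 | (2S)-6-geranyl-5,7-bis(methoxymethoxy)-2-[4-(methoxymethoxy)phenyl]chroman-4-one, formed in the flask in step 9 | O=C1C[C@@H](c2ccc(OCOC)cc2)Oc2cc(OCOC)c(C/C=C(\C)CCC=C(C)C)c(OCOC)c12 | intermediate
18 | Bonannione A, (2S)-6-[(2E)-3,7-dimethylocta-2,6-dien-1-yl]-5,7-dihydroxy-2-(4-hydroxyphenyl)chroman-4-one | CC(C)=CCC/C(C)=C/Cc1c(O)cc2c(c1O)C(=O)C[C@@H](c1ccc(O)cc1)O2 | target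

Total step count: 9 (steps 1–4 build ring A, steps 5–7 the ynoate, steps 8–9 join and unmask).
Longest linear sequence: 6 steps (1, 2, 3, 4, 8, 9).

Steps most likely to fail

1. Step 8 (Proposed new method). The acyl rhodium hydride may be lost to decarbonylation, or the ynoate to oligomerisation or phenol conjugate addition, before insertion. Enone 14 may also ring-close without the thiourea while the hydroacylation is still warm, which would erode the facial selectivity at C2.

2. Step 9. Protonation of the geranyl alkenes, followed by addition of the neighbouring phenols or of chloride across them, may compete with acetal exchange, and the transient acid may be esterified before it loses CO2. The fallback separates the two tasks and removes the acetals without a protic acid. Setting out from 15, TFA (1% in CH2Cl2, 0 °C) should ionise only the cumyl ester, and warming the resulting acid 16 to 40 °C should release CO2 and give 17, this time isolated. ZnBr2 with propane-1-thiol in CH2Cl2 at 0 °C should then transfer the three MOM groups to sulfur by Lewis-acid-assisted cleavage, coming back at 18. No compound outside the list is made (F0).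

3. Step 3. Hydroboration or isomerisation of the geranyl alkenes by iridium boryl and hydride species may compete with arene C–H borylation. The fallback installs the oxygen before the alkenes are present. Setting out from 2, the same borylation should give 2-[3,5-bis(methoxymethoxy)phenyl]-4,4,5,5-tetramethyl-1,3,2-dioxaborolane F1, and oxidation should give 3,5-bis(methoxymethoxy)phenol F2. Silylation (i-Pr3SiCl, imidazole, DMF) should give [3,5-bis(methoxymethoxy)phenoxy]tri(propan-2-yl)silane F3. Lithiation between the two MOM ethers (n-BuLi, THF, 0 °C) and allylation with 3 (CuI, 10 mol%) should give [4-geranyl-3,5-bis(methoxymethoxy)phenoxy]tri(propan-2-yl)silane F4, and Bu4NF in THF should free the phenol, coming back at 7.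

Further compounds
F0 | step 9 | none | none
F1 | step 3 | 2-[3,5-bis(methoxymethoxy)phenyl]-4,4,5,5-tetramethyl-1,3,2-dioxaborolane | COCOc1cc(OCOC)cc(B2OC(C)(C)C(C)(C)O2)c1
F2 | step 3 | 3,5-bis(methoxymethoxy)phenol | COCOc1cc(O)cc(OCOC)c1
F3 | step 3 | [3,5-bis(methoxymethoxy)phenoxy]tri(propan-2-yl)silane | COCOc1cc(OCOC)cc(O[Si](C(C)C)(C(C)C)C(C)C)c1
F4 | step 3 | [4-geranyl-3,5-bis(methoxymethoxy)phenoxy]tri(propan-2-yl)silane | COCOc1cc(O[Si](C(C)C)(C(C)C)C(C)C)cc(OCOC)c1C/C=C(\C)CCC=C(C)C
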